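We judge the slow flasks by one clock: the full-charge hours, which come to 10.0 h for red, violet and grey, that is, the time a flask runs with its whole charge inside.

| flask | electrophile | nucleophile | free base | remark | time |
|---|---|---|---|---|---|
| midnight | 0.40 M | 0.36 M | 0.40 M | run made earlier |  |
| dusk | 0.40 M | 0.24 M | 0.40 M | run made earlier |  |
| summer | 0.40 M | 0.54 M | 0.40 M | run made earlier |  |
| dawn | 0.40 M | 0.36 M | 0.60 M | run made earlier |  |
| red | 0.40 M | 0.360 M (fed, over 15 h) | 0.400 M | all else is in the flask from the start; the feed brings no volume worth counting | 25 h |
| violet | 0.40 M (in portions, 3, over 15 h) | 0.360 M | 0.400 M | first portion at the start, last at 15 h | 25 h |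
| grey | 0.40 M (fed, over 15 h) | 0.360 M | 0.400 M | all else is in the flask from the start; the feed brings no volume worth counting | 25 h |
| blue | 0.40 M | 0.360 M | 0.400 M | everything together at the start | 25 h |

| run | time / h | product / % | electrophile / % |
|---|---|---|---|
| midnight | 4.00 | 45.0 | 54.8 |
| midnight | 8.00 | 61.4 | 38.6 |
| midnight | 12.0 | 68.7 | 31.9 |
| midnight | 15.0 | 71.6 | 28.2 |
| midnight | 20.0 | 75.5 | 25.4 |
| midnight | 25.0 | 76.2 | 23.3 |
| dusk | 3.00 | 28.6 | 72.3 |
| dusk | 6.00 | 40.0 | 60.0 |
| dusk | 10.0 | 47.1 | 51.2 |
| dusk | 12.0 | 50.2 | 49.5 |
| dusk | 15.0 | 52.5 | 46.6 |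
| dusk | 20.0 | 55.3 | 44.8 |
| summer | 3.00 | 52.5 | 47.0 |
| summer | 6.00 | 71.9 | 28.9 |
| summer | 10.0 | 82.4 | 17.4 |
| summer | 12.0 | 85.3 | 14.5 |
| summer | 15.0 | 88.5 | 11.0 |
| summer | 20.0 | 92.7 | 8.0 |
| dawn | 2.00 | 29.1 | 70.5 |
| dawn | 5.00 | 50.2 | 50.1 |
| dawn | 10.0 | 66.5 | 34.0 |
| dawn | 15.0 | 73.0 | 27.1 |
| dawn | 20.0 | 76.3 | 24.4 |

(readings scatter by 0.5 percentage points)

- a reading or a percentage of product counts all its forms, free or not

- the best flask by amount of product, in percent of the electrophile charged; "all alike" if 1.5 percentage points covers them all (red / violet / grey / blue / all alike)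
- amount of product at the end, in percent of the electrophile charged, red
- amount of product at the end, in percent of the electrophile charged, violet
- amount of product at the end, in percent of the electrophile charged, grey
- amount of product at the end, in percent of the electrophile charged, blue

Blue is the midnight recipe, so one extreme is simply read: 76.2% at 25.0 h. The other extreme lets nothing react before the last addition, which makes a slow flask a midnight run stopped at 10.0 h. Between the readings 61.4% and 68.7%, that gives 65.1%.

A real feed reacts on the way, which by itself counts upward from the low extreme. But follow one free-base molecule. We suspect it waits for something the coupling releases, and may be lost while it waits. Dawn, charged with 0.60 M of free base, leads midnight at 15.0 h, 73.0% against 71.6% in readings that scatter by 0.5 percentage points, so free base appears to matter late, and red, violet and grey hold back part of their charge until 15 h, which we expect to keep it waiting. We therefore put the slow flasks near the low extreme, well under blue.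

The forecast also names blue, with 76.5% there, but gives red 72.5%, violet 71.4% and grey 72.8%; its red stands 7.4 points above our low extreme. Its ground: “Feeding only delays the bimolecular reaction”.

The flasks give blue as best: red 65.0%, violet 66.1%, grey 65.2%, blue 76.7%.

    2 free base → homo dimer (k = 0.320 /M/h)
    electrophile + nucleophile → acid set free + product (k = 0.610 /M/h)
    nucleophile + acid set free ⇌ protonated nucleophile, settled at all times (K = 130 /M)
    crystals ⇌ product, rate k4*(cs4 - [product]) while solid is left; crystals form when [product] > cs4 (solubility = 5.50 mM, k = 3.40 /h)
    acid set free + free base ⇌ salt of the base, settled at all times (K = 12000 /M)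

Red lands level with the low extreme, though it already held 51.9% at 15.0 h, and it has not come to rest. At 25.0 h red keeps, unbound, 35% of its electrophile, 7.2% of its nucleophile and 0.15% of its free base, and homo dimer holds 58.9% of the base charge, against 33.6% in blue. Red read at 96.0 h, after 81.0 h of full-charge hours, reaches 76.1%, level with blue at 25.0 h. At ten times the time, red gains 17 points and blue 9.8 points, ending at 81.6% against 86.5%.

The numbers in the tables come from a simulation from invented constants, and the scatter is random.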